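**Retrosynthetic overview**
1. Target 25 ⇐ Heck arylation of the C4 acrylate 22 with iodobenzene and desilylation; 22 ⇐ methyl addition to the C4 ketone 18 with in-flask acryloylation (sets C4).
2. 18 (C4=O, 5α-H, Δ6, 7-iPr) ⇐ SmI2 reductive deconjugation of the γ-acetoxy enone 16 (sets C5) ⇐ isopropyl addition at C7 of ene-dione 13 ⇐ γ-C–H oxidation of enone 12.
3. 12 ⇐ trans-diol 11 ⇐ ketol 10 ⇐ key step: oxidative one-carbon ring expansion (1,2-shift of C3 from the carbonyl carbon to a diazo carbon) of the cyclopentanone of the (R)-Hajos–Parrish ketone 5 (sets C2; C1 follows by reduction).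
4. 5 ⇐ D-proline aldol cyclisation of triketone 3 (sets C10) ⇐ 2-methylcyclopentane-1,3-dione 1 + methyl vinyl ketone 2.
5. Ring order: ring B first (Hajos–Parrish annulation), then ring A by 5→6 expansion of the second ring of 5; no later ring formation.

Assumption: in the explanations the decalin is numbered as in eudesmanes (ring A = C1–C5, C10; ring B = C5–C10; angular methyl on C10; β = the face of that methyl). The C7 configuration drawn for 15 and 16 (α-face addition) is immaterial because step 8 erases it.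

**Route**

Step 1
Reactants: 1 2-methylcyclopentane-1,3-dione; 2 but-3-en-2-one (methyl vinyl ketone)
Product: 3 2-methyl-2-(3-oxobutyl)cyclopentane-1,3-dione
Conditions: H2O, AcOH (cat.), 70 °C
Reagents that add atoms: none
Why: Michael addition of the acidic 1,3-dione to the enone in water; the new quaternary carbon is still prochiral.

Step 2
Reactants: 3 2-methyl-2-(3-oxobutyl)cyclopentane-1,3-dione
Product: 5 (7aR)-7a-methyl-2,3,7,7a-tetrahydro-1H-indene-1,5(6H)-dione, via Hajos ketol 4 (not isolated)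
Conditions: D-proline (3 mol%), DMF, rt; then H2SO4 (cat.), 95 °C
Reagents that add atoms: none
Why: Hajos–Parrish–Eder–Sauer–Wiechert reaction: the D-proline enamine of the side-chain ketone attacks one enantiotopic ring carbonyl to give the cis-ketol, and acid dehydration gives the enone with C10 set as R (mirror image of the L-proline series, about 93–95% ee, raised by crystallisation).

Step 3
Reactants: 5 (7aR)-7a-methyl-2,3,7,7a-tetrahydro-1H-indene-1,5(6H)-dione; 6 (trimethylsilyl)diazomethane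
Product: 10 (2S,8aR)-2-hydroxy-8a-methyl-3,4,8,8a-tetrahydronaphthalene-1,6(2H,7H)-dione, via enol silane 7 (not isolated), via silyloxy epoxide 8 (not isolated), via silyloxy ketone 9 (not isolated)
Conditions: 6 (1.3 equiv), Sc(OTf)3 (5 mol%), CH2Cl2, −78 → −20 °C; then DMDO/acetone, −78 → −30 °C; then citric acid, MeOH, 0 °C
Reagents that add atoms: dimethyldioxirane, CC1(C)OO1
Why: Proposed new method: a one-flask oxidative ring homologation (formal insertion of CH–OH into the C(O)–CH2 bond) in which Sc(III) activates the strained, non-conjugated cyclopentanone in preference to the vinylogous enone carbonyl, the diazo carbon adds, the less substituted CH2 (C3) migrates anti to N2 as in the D-homoannulation of 17-oxo steroids, C→O silyl shift gives the regiodefined enol silane 7, and DMDO epoxidises it anti to the angular methyl so that the Rubottom silyl shift and methanolysis leave the 2α (equatorial, 2S) alcohol; the closest known reactions are the Lewis-acid-catalysed silyldiazomethane homologation of cycloalkanones and the Rubottom oxidation, which to my knowledge have not been run as one operation or on a Hajos–Parrish dione.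

Step 4
Reactants: 10 (2S,8aR)-2-hydroxy-8a-methyl-3,4,8,8a-tetrahydronaphthalene-1,6(2H,7H)-dione
Product: 11 (4aR,5S,6S)-5,6-dihydroxy-4a-methyl-4,4a,5,6,7,8-hexahydronaphthalen-2(3H)-one
Conditions: NaBH4 (0.3 equiv), EtOH, −20 °C
Reagents that add atoms: none
Why: Chemoselective borohydride reduction of the activated saturated α-hydroxy ketone over the enone (as with the Wieland–Miescher ketone); hydride enters C1 from the α-face, anti to the angular methyl, giving the 1β-alcohol and hence the trans-diequatorial diol.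

Step 5
Reactants: 11 (4aR,5S,6S)-5,6-dihydroxy-4a-methyl-4,4a,5,6,7,8-hexahydronaphthalen-2(3H)-one
Product: 12 (4aR,5S,6S)-4a-methyl-5,6-bis[(triethylsilyl)oxy]-4,4a,5,6,7,8-hexahydronaphthalen-2(3H)-one
Conditions: TESOTf (2.5 equiv), 2,6-lutidine, CH2Cl2, −78 → 0 °C
Reagents that add atoms: triethylsilyl trifluoromethanesulfonate, CC[Si](CC)(CC)OS(=O)(=O)C(F)(F)F
Why: Silyl triflate silylation of both hydroxyls (including the neopentyl C1–OH) so that the organometallic steps and the late acylation see only the intended oxygen; no stereocenter changes.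

Step 6
Reactants: 12 (4aR,5S,6S)-4a-methyl-5,6-bis[(triethylsilyl)oxy]-4,4a,5,6,7,8-hexahydronaphthalen-2(3H)-one
Product: 13 (4aR,5S,6S)-4a-methyl-5,6-bis[(triethylsilyl)oxy]-4,4a,5,6-tetrahydronaphthalene-2,8(3H,7H)-dione
Conditions: Rh2(cap)4 (1 mol%), t-BuOOH (70% aq., 5 equiv), 1,2-dichloroethane, 40 °C
Reagents that add atoms: tert-butyl hydroperoxide, CC(C)(C)OO
Why: Dirhodium caprolactamate/TBHP allylic oxidation: t-BuOO• abstracts the γ-hydrogen at C4, the only allylic CH2 of the enone, and the mixed peroxide collapses to the ene-dione, as known for Δ4-3-oxo steroids going to Δ4-3,6-diones.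

Step 7
Reactants: 13 (4aR,5S,6S)-4a-methyl-5,6-bis[(triethylsilyl)oxy]-4,4a,5,6-tetrahydronaphthalene-2,8(3H,7H)-dione; 14 isopropylmagnesium chloride
Product: 16 (2S,4aR,5S,6S)-4a-methyl-8-oxo-2-(propan-2-yl)-5,6-bis[(triethylsilyl)oxy]-2,3,4,4a,5,6,7,8-octahydronaphthalen-2-yl acetate, via magnesium alkoxide 15 (not isolated)
Conditions: 14 (1.2 equiv), LaCl3·2LiCl, THF, −78 °C; then Ac2O, DMAP (cat.), −78 → 0 °C
Reagents that add atoms: acetic anhydride, CC(=O)OC(C)=O
Why: Lanthanide-promoted Grignard 1,2-addition goes to the unhindered C7 carbonyl because the C4 carbonyl is shielded by the 1,3-related angular methyl and the fully substituted C5, and the tertiary alkoxide is acetylated in the flask; the new C7 center is lost in step 8.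

Step 8
Reactants: 16 (2S,4aR,5S,6S)-4a-methyl-8-oxo-2-(propan-2-yl)-5,6-bis[(triethylsilyl)oxy]-2,3,4,4a,5,6,7,8-octahydronaphthalen-2-yl acetate
Product: 18 (3S,4S,4aR,8aR)-4a-methyl-7-(propan-2-yl)-3,4-bis[(triethylsilyl)oxy]-3,4,4a,5,6,8a-hexahydronaphthalen-1(2H)-one, via samarium dienolate 17 (not isolated)
Conditions: SmI2 (2.5 equiv), MeOH (5 equiv), THF, −78 °C
Reagents that add atoms: none
Why: SmI2 reductive elimination of a γ-acetoxy enone: two electron transfers expel acetate and give the dienolate, which is protonated kinetically at the α-carbon C5 from the α-face (anti to the C10 methyl), setting the trans ring fusion (5α-H) and leaving the Δ6 alkene that carries the isopropyl group.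

Step 9
Reactants: 18 (3S,4S,4aR,8aR)-4a-methyl-7-(propan-2-yl)-3,4-bis[(triethylsilyl)oxy]-3,4,4a,5,6,8a-hexahydronaphthalen-1(2H)-one; 19 methyllithium; 20 prop-2-enoyl chloride (acryloyl chloride)
Product: 22 (1S,3S,4S,4aR,8aR)-1,4a-dimethyl-7-(propan-2-yl)-3,4-bis[(triethylsilyl)oxy]-1,2,3,4,4a,5,6,8a-octahydronaphthalen-1-yl prop-2-enoate, via lithium alkoxide 21 (not isolated)
Conditions: 19 (1.2 equiv), Et2O/THF, −78 °C; then 20 (2 equiv), −78 → 0 °C
Reagents that add atoms: none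
Why: 1,2-Addition of MeLi along the equatorial (α-face) trajectory, because axial approach is blocked by the 1,3-diaxial C10 methyl (as for 6-oxo-5α-steroids), gives the 4α-methyl-4β-alkoxide (4S), and the hindered tertiary lithium alkoxide is O-acylated in the same flask by the acid chloride.

Step 10
Reactants: 22 (1S,3S,4S,4aR,8aR)-1,4a-dimethyl-7-(propan-2-yl)-3,4-bis[(triethylsilyl)oxy]-1,2,3,4,4a,5,6,8a-octahydronaphthalen-1-yl prop-2-enoate; 23 iodobenzene
Product: 25 (1S,3S,4S,4aR,8aR)-3,4-dihydroxy-1,4a-dimethyl-7-(propan-2-yl)-1,2,3,4,4a,5,6,8a-octahydronaphthalen-1-yl (2E)-3-phenylprop-2-enoate, via bis-TES cinnamate 24 (not isolated)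
Conditions: Pd(OAc)2 (5 mol%), P(o-tol)3 (10 mol%), Et3N, MeCN, 80 °C; then HF·pyridine, THF, 0 °C → rt
Reagents that add atoms: none
Why: Mizoroki–Heck arylation of the acrylate (syn-insertion and syn-β-hydride elimination give the E-cinnamate, the trisubstituted ring alkene is inert), then fluoride cleaves both TES ethers without touching the hindered tertiary ester.

**Compound list**
1 | 2-methylcyclopentane-1,3-dione | CC1C(=O)CCC1=O | starting material
2 | but-3-en-2-one (methyl vinyl ketone) | CC(=O)C=C | starting material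
3 | 2-methyl-2-(3-oxobutyl)cyclopentane-1,3-dione | CC(=O)CCC1(C)C(=O)CCC1=O | intermediate
4 | (3aR,7aR)-3a-hydroxy-7a-methylhexahydro-1H-indene-1,5(6H)-dione (Hajos ketol) | C[C@@]12CCC(=O)C[C@]1(O)CCC2=O | intermediate
5 | (7aR)-7a-methyl-2,3,7,7a-tetrahydro-1H-indene-1,5(6H)-dione ((R)-Hajos–Parrish ketone) | C[C@@]12CCC(=O)C=C1CCC2=O | intermediate
6 | (trimethylsilyl)diazomethane | C[Si](C)(C)C=[N+]=[N-] | starting material
7 | (4aR)-4a-methyl-5-[(trimethylsilyl)oxy]-4,4a,7,8-tetrahydronaphthalen-2(3H)-one | C[C@@]12CCC(=O)C=C1CCC=C2O[Si](C)(C)C | intermediate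
8 | 5,6-epoxide of 7 with the epoxide oxygen anti to the 4a-methyl (5-silyloxy oxirane) | C[C@@]12CCC(=O)C=C1CC[C@@H]3O[C@]23O[Si](C)(C)C | intermediate
9 | (2S,8aR)-8a-methyl-2-[(trimethylsilyl)oxy]-3,4,8,8a-tetrahydronaphthalene-1,6(2H,7H)-dione | C[C@@]12CCC(=O)C=C1CC[C@H](O[Si](C)(C)C)C2=O | intermediate
10 | (2S,8aR)-2-hydroxy-8a-methyl-3,4,8,8a-tetrahydronaphthalene-1,6(2H,7H)-dione | C[C@@]12CCC(=O)C=C1CC[C@H](O)C2=O | intermediate
11 | (4aR,5S,6S)-5,6-dihydroxy-4a-methyl-4,4a,5,6,7,8-hexahydronaphthalen-2(3H)-one | C[C@@]12CCC(=O)C=C1CC[C@H](O)[C@H]2O | intermediate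
12 | (4aR,5S,6S)-4a-methyl-5,6-bis[(triethylsilyl)oxy]-4,4a,5,6,7,8-hexahydronaphthalen-2(3H)-one | C[C@@]12CCC(=O)C=C1CC[C@H](O[Si](CC)(CC)CC)[C@H]2O[Si](CC)(CC)CC | intermediate
13 | (4aR,5S,6S)-4a-methyl-5,6-bis[(triethylsilyl)oxy]-4,4a,5,6-tetrahydronaphthalene-2,8(3H,7H)-dione | C[C@@]12CCC(=O)C=C1C(=O)C[C@H](O[Si](CC)(CC)CC)[C@H]2O[Si](CC)(CC)CC | intermediate
14 | isopropylmagnesium chloride | CC(C)[Mg]Cl | starting material
15 | chloromagnesium (2S,4aR,5S,6S)-4a-methyl-8-oxo-2-(propan-2-yl)-5,6-bis[(triethylsilyl)oxy]-2,3,4,4a,5,6,7,8-octahydronaphthalen-2-olate | C[C@@]12CC[C@@](C(C)C)(O[Mg]Cl)C=C1C(=O)C[C@H](O[Si](CC)(CC)CC)[C@H]2O[Si](CC)(CC)CC | intermediate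
16 | (2S,4aR,5S,6S)-4a-methyl-8-oxo-2-(propan-2-yl)-5,6-bis[(triethylsilyl)oxy]-2,3,4,4a,5,6,7,8-octahydronaphthalen-2-yl acetate | C[C@@]12CC[C@@](C(C)C)(OC(C)=O)C=C1C(=O)C[C@H](O[Si](CC)(CC)CC)[C@H]2O[Si](CC)(CC)CC | intermediate
17 | diiodosamarium(III) (3S,4S,4aR)-4a-methyl-7-(propan-2-yl)-3,4-bis[(triethylsilyl)oxy]-2,3,4,4a,5,6-hexahydronaphthalen-1-olate (dienolate) | C[C@@]12CCC(C(C)C)=CC1=C(O[Sm](I)I)C[C@H](O[Si](CC)(CC)CC)[C@H]2O[Si](CC)(CC)CC | intermediate
18 | (3S,4S,4aR,8aR)-4a-methyl-7-(propan-2-yl)-3,4-bis[(triethylsilyl)oxy]-3,4,4a,5,6,8a-hexahydronaphthalen-1(2H)-one | C[C@@]12CCC(C(C)C)=C[C@H]1C(=O)C[C@H](O[Si](CC)(CC)CC)[C@H]2O[Si](CC)(CC)CC | intermediate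
19 | methyllithium | [Li]C | starting material
20 | prop-2-enoyl chloride (acryloyl chloride) | C=CC(=O)Cl | starting material
21 | lithium (1S,3S,4S,4aR,8aR)-1,4a-dimethyl-7-(propan-2-yl)-3,4-bis[(triethylsilyl)oxy]-1,2,3,4,4a,5,6,8a-octahydronaphthalen-1-olate | C[C@@]12CCC(C(C)C)=C[C@H]1[C@@](C)(O[Li])C[C@H](O[Si](CC)(CC)CC)[C@H]2O[Si](CC)(CC)CC | intermediate
22 | (1S,3S,4S,4aR,8aR)-1,4a-dimethyl-7-(propan-2-yl)-3,4-bis[(triethylsilyl)oxy]-1,2,3,4,4a,5,6,8a-octahydronaphthalen-1-yl prop-2-enoate | C[C@@]12CCC(C(C)C)=C[C@H]1[C@@](C)(OC(=O)C=C)C[C@H](O[Si](CC)(CC)CC)[C@H]2O[Si](CC)(CC)CC | intermediate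
23 | iodobenzene | Ic1ccccc1 | starting material
24 | (1S,3S,4S,4aR,8aR)-1,4a-dimethyl-7-(propan-2-yl)-3,4-bis[(triethylsilyl)oxy]-1,2,3,4,4a,5,6,8a-octahydronaphthalen-1-yl (2E)-3-phenylprop-2-enoate | C[C@@]12CCC(C(C)C)=C[C@H]1[C@@](C)(OC(=O)/C=C/c1ccccc1)C[C@H](O[Si](CC)(CC)CC)[C@H]2O[Si](CC)(CC)CC | intermediate
25 | (1S,3S,4S,4aR,8aR)-3,4-dihydroxy-1,4a-dimethyl-7-(propan-2-yl)-1,2,3,4,4a,5,6,8a-octahydronaphthalen-1-yl (2E)-3-phenylprop-2-enoate (CNP0222501.2) | CC(C)C1=C[C@@H]2[C@@](C)(CC1)[C@H](O)[C@@H](O)C[C@]2(C)OC(=O)/C=C/c1ccccc1 | target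

**Step count and risks**
Total steps: 10. Longest linear sequence: 10 steps (1 → 25).

Steps most likely to fail:

Step 3 (the proposed oxidative ring homologation). The risks are competing activation of the enone by scandium, incomplete C→O silyl transfer, and oxidant incompatibility in one flask. The fallback uses only known chemistry, sets out from 5 and returns at 10. Compound 5 is homologated with ethyl diazoacetate and BF3·OEt2 in CH2Cl2 at 0 °C (classical diazoacetate ring expansion, same methylene migration) to give ethyl (8aR)-1-hydroxy-8a-methyl-6-oxo-3,4,6,7,8,8a-hexahydronaphthalene-2-carboxylate F1, the enolised β-keto ester. F1 is the only 1,3-dicarbonyl present, so DMDO hydroxylates it at C2 to give ethyl (2S,8aR)-2-hydroxy-8a-methyl-1,6-dioxo-1,2,3,4,6,7,8,8a-octahydronaphthalene-2-carboxylate F2 (C2 configuration immaterial). LiOH in THF/water gives (2S,8aR)-2-hydroxy-8a-methyl-1,6-dioxo-1,2,3,4,6,7,8,8a-octahydronaphthalene-2-carboxylic acid F3, which on acidification and gentle warming decarboxylates through the enediol. Protonation at the less hindered C2 and equilibration to the equatorial alcohol give 10.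

Step 7 (addition to one of two conjugated carbonyls). The risks are attack at C4, conjugate addition, enolisation or electron transfer to the ene-dione. The fallback changes the order so that only one ketone is present; it sets out from 12 and returns at 16. Isopropylmagnesium chloride with LaCl3·2LiCl adds to the single enone carbonyl of 12 to give chloromagnesium (2S,4aR,5S,6S)-4a-methyl-2-(propan-2-yl)-5,6-bis[(triethylsilyl)oxy]-2,3,4,4a,5,6,7,8-octahydronaphthalen-2-olate F4. Acetic anhydride in the same flask converts it into (2S,4aR,5S,6S)-4a-methyl-2-(propan-2-yl)-5,6-bis[(triethylsilyl)oxy]-2,3,4,4a,5,6,7,8-octahydronaphthalen-2-yl acetate F5. Allylic oxidation of F5 with CrO3·3,5-dimethylpyrazole in CH2Cl2 at −20 °C (C4 is its only allylic CH2) gives 16.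

Step 9 (addition to a hindered, enolisable β,γ-unsaturated ketone and acylation of a hindered alkoxide). The risks are deprotonation at C5 or C3 by MeLi and slow or messy acryloylation. The fallback separates the two events and builds the cinnamate by a Wittig reaction instead of a Heck reaction; it sets out from 18 and returns at 24. MeMgBr with LaCl3·2LiCl in THF at −40 °C and aqueous work-up give (1S,3S,4S,4aR,8aR)-1,4a-dimethyl-7-(propan-2-yl)-3,4-bis[(triethylsilyl)oxy]-1,2,3,4,4a,5,6,8a-octahydronaphthalen-1-ol F6. Bromoacetyl bromide and pyridine give the corresponding bromoacetate, (1S,3S,4S,4aR,8aR)-1,4a-dimethyl-7-(propan-2-yl)-3,4-bis[(triethylsilyl)oxy]-1,2,3,4,4a,5,6,8a-octahydronaphthalen-1-yl bromoacetate F7. Triphenylphosphine in toluene gives the phosphonium bromide, [2-oxo-2-(F6-oxy)ethyl]triphenylphosphonium bromide F8. K2CO3 generates the stabilised ylide, the F6 ester of (triphenyl-λ5-phosphanylidene)acetic acid F9, which condenses with benzaldehyde to the E-cinnamate 24. The fluoride treatment of step 10 then gives 25.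

Further compounds
F1 | step 3 | ethyl (8aR)-1-hydroxy-8a-methyl-6-oxo-3,4,6,7,8,8a-hexahydronaphthalene-2-carboxylate | C[C@@]12CCC(=O)C=C1CCC(C(=O)OCC)=C2O
F2 | step 3 | ethyl (2S,8aR)-2-hydroxy-8a-methyl-1,6-dioxo-1,2,3,4,6,7,8,8a-octahydronaphthalene-2-carboxylate | C[C@@]12CCC(=O)C=C1CC[C@@](O)(C(=O)OCC)C2=O
F3 | step 3 | (2S,8aR)-2-hydroxy-8a-methyl-1,6-dioxo-1,2,3,4,6,7,8,8a-octahydronaphthalene-2-carboxylic acid | C[C@@]12CCC(=O)C=C1CC[C@@](O)(C(=O)O)C2=O
F4 | step 7 | chloromagnesium (2S,4aR,5S,6S)-4a-methyl-2-(propan-2-yl)-5,6-bis[(triethylsilyl)oxy]-2,3,4,4a,5,6,7,8-octahydronaphthalen-2-olate | C[C@@]12CC[C@@](C(C)C)(O[Mg]Cl)C=C1CC[C@H](O[Si](CC)(CC)CC)[C@H]2O[Si](CC)(CC)CC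
F5 | step 7 | (2S,4aR,5S,6S)-4a-methyl-2-(propan-2-yl)-5,6-bis[(triethylsilyl)oxy]-2,3,4,4a,5,6,7,8-octahydronaphthalen-2-yl acetate | C[C@@]12CC[C@@](C(C)C)(OC(C)=O)C=C1CC[C@H](O[Si](CC)(CC)CC)[C@H]2O[Si](CC)(CC)CC
F6 | step 9 | (1S,3S,4S,4aR,8aR)-1,4a-dimethyl-7-(propan-2-yl)-3,4-bis[(triethylsilyl)oxy]-1,2,3,4,4a,5,6,8a-octahydronaphthalen-1-ol | C[C@@]12CCC(C(C)C)=C[C@H]1[C@@](C)(O)C[C@H](O[Si](CC)(CC)CC)[C@H]2O[Si](CC)(CC)CC
F7 | step 9 | (1S,3S,4S,4aR,8aR)-1,4a-dimethyl-7-(propan-2-yl)-3,4-bis[(triethylsilyl)oxy]-1,2,3,4,4a,5,6,8a-octahydronaphthalen-1-yl bromoacetate | C[C@@]12CCC(C(C)C)=C[C@H]1[C@@](C)(OC(=O)CBr)C[C@H](O[Si](CC)(CC)CC)[C@H]2O[Si](CC)(CC)CC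
F8 | step 9 | [2-oxo-2-(F6-oxy)ethyl]triphenylphosphonium bromide | C[C@@]12CCC(C(C)C)=C[C@H]1[C@@](C)(OC(=O)C[P+](c1ccccc1)(c1ccccc1)c1ccccc1)C[C@H](O[Si](CC)(CC)CC)[C@H]2O[Si](CC)(CC)CC.[Br-]
F9 | step 9 | F6 ester of (triphenyl-λ5-phosphanylidene)acetic acid (stabilised ylide) | C[C@@]12CCC(C(C)C)=C[C@H]1[C@@](C)(OC(=O)C=P(c1ccccc1)(c1ccccc1)c1ccccc1)C[C@H](O[Si](CC)(CC)CC)[C@H]2O[Si](CC)(CC)CC
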